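Ines reads the earlier runs as a matter of ceilings and Tomas as a matter of enzyme, which is the old dispute of thermodynamic against kinetic control.

| setting | gamma | zeta | delta | larch | alder | oak | elm |
|---|---|---|---|---|---|---|---|
| starting material | 0.10 M | 0.10 M | 0.27 M | 0.40 M | 0.10 M | 0.10 M | 0.15 M |
| protic impurity | 0.010 M | 0.010 M | 0.010 M | 0.0100 M | 0.0100 M | 0.0100 M | 0.0100 M |
| enzyme | 0.0021 mol% | 0.0086 mol% | 0.0063 mol% | 0.0063 mol% | 0.0063 mol% | 0.003 mol% | 0.01 mol% |
| remark | run made earlier | run made earlier | run made earlier |  |  |  |  |
| time |  |  |  | 25 min | 25 min | 25 min | 25 min |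

| run | time / min | product / % | starting material / % |
|---|---|---|---|
| gamma | 2.00 | 5.0 | 91.7 |
| gamma | 4.00 | 7.3 | 85.0 |
| gamma | 8.00 | 14.7 | 76.4 |
| gamma | 12.0 | 21.4 | 68.6 |
| gamma | 25.0 | 36.2 | 54.6 |
| zeta | 2.00 | 14.4 | 79.8 |
| zeta | 6.00 | 35.8 | 54.9 |
| zeta | 12.0 | 49.0 | 41.6 |
| zeta | 20.0 | 54.7 | 36.2 |
| zeta | 25.0 | 54.1 | 36.6 |
| delta | 2.00 | 13.7 | 83.0 |
| delta | 4.00 | 25.6 | 70.8 |
| delta | 8.00 | 42.9 | 53.5 |
| delta | 12.0 | 50.7 | 44.3 |
| delta | 25.0 | 57.5 | 38.6 |

(each reading ± 0.5 percentage points)



1. the flasks put in order of amount of product, in percent of the starting material charged, best first, at 25 min (larch / alder / oak / elm)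
2. the same order at 80 s (larch / alder / oak / elm)
3. the amount of product, in percent of the starting material charged of the flask you put first, at 25 min
4. the amount of product, in percent of the starting material charged of the flask you put last, at 25 min

Ines starts from delta's last reading, where product and starting material add up to 96.1%. The gap is about c(protic impurity)/c(starting material), 3.70%. So she counts that share as lost and gives the remainder delta's split, which puts larch's ceiling at 58.2% and elm's at 55.7%; larch, she says, ends higher than elm.

Tomas answers with gamma and zeta: the same charges, loadings of 0.0021 mol% and 0.0086 mol%, product 36.2% and 54.1% at 25.0 min. Elm has a higher loading of enzyme on starting material than larch, so he puts elm first.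

My own reckoning asks how far each flask has come. Delta closes the gap to its ceiling at 0.171 min⁻¹, read at 8.00 min. Larch has delta's loading, so on that rate I give it a clock count, the closing rate times the time allowed, of 4.28. The product is then the ceiling less a gap that shrinks as e^-n, which gives larch 57.4%. Ines is right at that count. At 80 s, though, larch has 0.228 and elm, scaled by loading with the rate otherwise unchanged, 0.363, and there Tomas is right. Oak, counted from gamma and scaled by loading, has 1.58; with zeta's last reading as its ceiling, that gives 43.0%.

The forecast sides with Ines at the long time: larch > elm > alder > oak, with 58.2% (57% to 59.2%) and 43.2% (41% to 45.2%). At 80 s it gives elm > larch > alder > oak. Its ground for a ceiling is “so the reaction is reversible”. For larch it stands above my figure.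

The flasks give larch > elm > alder > oak, with 58.2% and 43.9%, and elm > larch > alder > oak at 80 s.

    starting material + enzyme ⇌ complex (K = 24.0 M⁻¹, k = 29000 M⁻¹ s⁻¹)
    starting material + protic impurity → quenched substrate (k = 3.30 M⁻¹ min⁻¹)
    complex ⇌ enzyme + product (K = 0.0620 M, k = 1400 min⁻¹)

Elm's 55.8% stands below larch's 58.2% at 25 min, the order Ines gave. Tomas keeps the early region, where elm's 13.5% stands above larch's 10.2%. Left ten times as long, larch gives 58.3%, a gain of 0.10 percentage points, less than the gap of 0.8 points reckoned from a count of 4.28; larch stands nearer its end than that count reckoned.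

A lower count for larch is one way to another order. With 0.0025 mol% of enzyme, larch's count scales to 1.70, which reckons 47.6%. That flask gives 49.8%, below elm and alder as they stand.

The numbers in the tables were generated by integration with made-up constants, and the scatter is random.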